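**Strategy.** Ring A is cut at C3a–C4 and C5–C6. This exposes the adjacent quaternary carbons C4 and C5, whose cis methyls and cis one-carbon groups (the C4 carboxyl and the first chain carbon on C5) are the imprint of 2,3-dimethylmaleic anhydride. A single auxiliary-controlled Diels–Alder reaction with a 1-amino-3-siloxybutadiene closes ring A, creates both quaternary centres and, once the amine is expelled, leaves a C7 enone from which ring B and the C7 methyl are grown. The precursor is the TBS dienol ether of a vinylogous amide of (2R,5R)-2,5-diphenylpyrrolidine. The anhydride then rides through as a spectator and is opened at its C5 carbonyl only at the end.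

Key step: step 3

Atom labels follow the indene numbering of the target (C1–C7a; ring A six-membered, ring B five-membered).

Assumption 1: the (2R,5R) auxiliary is taken to favour the endo approach leading to (3aS,7aR)-9; if the sense proves opposite, (2S,5S)-2 is used and nothing else changes.

Assumption 2: the (Sa,S,S)-phosphoramidite is taken to give the (R)-configured but-3-en-2-yl centre (C1) in step 5; otherwise its mirror image is used.

**Step 1**
Reactants: 1 (E)-4-methoxybut-3-en-2-one; 2 (2R,5R)-2,5-diphenylpyrrolidine
Product: 3 (E)-4-[(2R,5R)-2,5-diphenylpyrrolidin-1-yl]but-3-en-2-one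
Conditions: THF, 23 → 60 °C
Reagents that add atoms: none
Why: addition–elimination of the secondary amine at the β-carbon of the vinylogous ester expels methanol and should give the more stable E vinylogous amide.

**Step 2**
Reactants: 3 (E)-4-[(2R,5R)-2,5-diphenylpyrrolidin-1-yl]but-3-en-2-one
Product: 5 (E)-3-(tert-butyldimethylsilyloxy)-1-[(2R,5R)-2,5-diphenylpyrrolidin-1-yl]buta-1,3-diene, via potassium dienolate 4 (not isolated)
Conditions: KN(SiMe3)2, THF, −78 °C; then tBuMe2SiCl, −78 → 23 °C
Reagents that add atoms: tert-butyldimethylsilyl chloride, CC(C)(C)[Si](C)(C)Cl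
Why: kinetic deprotonation of the methyl ketone and O-silylation of the cross-conjugated enolate (silyl enol ether formation) should give the aminosiloxy diene with the E enamine geometry retained.

**Step 3**
Reactants: 5 (E)-3-(tert-butyldimethylsilyloxy)-1-[(2R,5R)-2,5-diphenylpyrrolidin-1-yl]buta-1,3-diene; 6 2,3-dimethylmaleic anhydride
Product: 9 (3aS,7aR)-3a,7a-dimethyl-3a,7a-dihydro-2-benzofuran-1,3,5(4H)-trione (enone anhydride: C7 ketone; C7a=C3a alkene; C4/C5 methyls cis), via silyl enol ether cycloadduct 7 (not isolated), via beta-amino ketone 8 (not isolated)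
Conditions: PhMe (2 M), 70 °C, sealed tube; then HF (48% aq.), MeCN, 0 → 23 °C
Reagents that add atoms: none
Why: The electron-rich diene should add to the anhydride in a concerted but strongly asynchronous [4+2] cycloaddition in which the C5–C6 bond (diene CH2 terminus) leads and the C3a–C4 bond follows; aqueous HF then cleaves the silyl enol ether of 7, and the β-amino ketone 8 loses the protonated amine by E1cB elimination to give the C7a=C3a enone. The closest known chemistry is the Diels–Alder reaction of 1-amino-3-siloxybutadienes carrying this C2-symmetric pyrrolidine with acrylates, methacrolein and maleic-type dienophiles, which gives 4-substituted cyclohex-2-enones after amine loss. Ring A is closed by the cycloaddition itself, the two new σ bonds joining both diene termini to the two alkene carbons of 6 in one six-membered transition state. C4 and C5 are created together with cis methyls because addition to the cyclic alkene is suprafacial, and their absolute configuration is set by the auxiliary, whose phenyl groups differentiate the diene faces. Because the amine-bearing centre is erased, the enantiomer of 9 is fixed by the combination of diene face and endo/exo orientation, so both must be uniform; the anhydride carbonyls are expected endo, and the symmetric dienophile raises no regiochemical question. Acid keeps the liberated amine protonated so that it cannot acylate the anhydride, and any diacid formed on work-up should re-close on concentration.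

**Step 4**
Reactants: 9 enone anhydride; 10 isopropenylmagnesium bromide
Product: 11 trimethylsilyl enol ether (C7–OSiMe3, C7=C7a; isopropenyl on C3a cis to the C4/C5 methyls; anhydride intact)
Conditions: 10 (2.2 equiv), CuBr·SMe2 (1.1 equiv), THF, −78 → −40 °C; then Me3SiCl, 9, −78 °C; Et3N quench
Reagents that add atoms: chlorotrimethylsilane, C[Si](C)(C)Cl
Why: silyl-chloride-accelerated conjugate addition of the magnesium diisopropenylcuprate should place isopropenyl at C3a on the convex, methyl-bearing face of the cis-fused bicycle, anti to the pseudo-axial C4 acyl bond; the anhydride carbonyls, each on a fully substituted carbon, should not be attacked at −78 °C, and the enolate is trapped regiospecifically at C7=C7a.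

**Step 5**
Reactants: 11 trimethylsilyl enol ether; 12 (E)-but-2-en-1-yl methyl carbonate
Product: 13 C7 ketone with (2R)-but-3-en-2-yl on C7a (trans to the C3a isopropenyl) and the anhydride intact
Conditions: [Ir(cod)Cl]2 (2.5 mol%), (Sa)-(1,1'-binaphthalene-2,2'-diyl) N,N-bis[(S)-1-phenylethyl]phosphoramidite (5 mol%), CsF (0.4 equiv), ZnF2 (1.5 equiv), DME, 50 °C
Reagents that add atoms: none
Why: iridium-catalysed branched-selective allylic alkylation of the fluoride-activated silyl enol ether, in which C7a attacks the substituted allyl terminus from the face anti to the neighbouring isopropenyl group (C3a/C7a trans) while the phosphoramidite controls the new methyl-bearing centre C1.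

**Step 6**
Reactants: 13 allylated ketone
Product: 14 1,3,4,5-tetramethyl-7-oxo-3a,4,5,6,7,7a-hexahydro-1H-indene-4,5-dicarboxylic anhydride (trans ring fusion; C1 methyl cis to H-7a)
Conditions: RuCl2(=CHPh)(PCy3)(H2IMes) (second-generation Grubbs catalyst, 5 mol%), CH2Cl2, 40 °C
Reagents that add atoms: none
Why: ring-closing metathesis between the vinyl and isopropenyl groups, held gauche by their trans-diequatorial arrangement, should close ring B as the trisubstituted C2=C3 cyclopentene with loss of ethene under neutral conditions that leave C7a and C1 untouched.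

**Step 7**
Reactants: 14 ring B ketone
Product: 16 C7 enol triflate (C6=C7), via lithium enolate 15 (not isolated)
Conditions: LiN(iPr)2, THF, −78 °C; then PhNTf2, −78 → 0 °C
Reagents that add atoms: N-phenylbis(trifluoromethanesulfonimide), O=S(=O)(N(c1ccccc1)S(=O)(=O)C(F)(F)F)C(F)(F)F
Why: kinetic deprotonation at the C6 methylene (the C7a methine is tertiary and would put an enolate double bond at the trans ring fusion) followed by O-triflation gives the C6=C7 enol triflate without disturbing C7a.

**Step 8**
Reactants: 16 enol triflate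
Product: 17 1,3,4,5,7-pentamethyl-3a,4,5,7a-tetrahydro-1H-indene-4,5-dicarboxylic anhydride
Conditions: Me4Sn, Pd(PPh3)4 (5 mol%), LiCl, DMF, 80 °C
Reagents that add atoms: tetramethylstannane, C[Sn](C)(C)C
Why: Stille cross-coupling of the enol triflate (oxidative addition, chloride-assisted transmetallation, reductive elimination) installs the C7 methyl at a fixed alkene position under neutral conditions that spare the anhydride.

**Step 9**
Reactants: 17 diene anhydride
Product: 19 hydroxy lactone (C4 carbonyl lactonised onto the C5-bound hemiacetal carbon; in equilibrium with the C5-formyl C4-carboxylic acid), via aluminium hemiacetal 18 (not isolated)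
Conditions: iBu2AlH (1.05 equiv), CH2Cl2, −78 °C; then aq. potassium sodium tartrate
Reagents that add atoms: none
Why: one equivalent of the bulky aluminium hydride should add to the less encumbered anhydride carbonyl, the one on C5 beside the sp2 C6–H (the C4 carbonyl is screened by C3a and the C3 methyl), and the tetrahedral aluminium alkoxide persists at −78 °C so that reduction stops at the hydroxy lactone.

**Step 10**
Reactants: 19 hydroxy lactone; 20 2-(triphenylphosphoranylidene)propanal
Product: 21 5-[(1E)-2-methyl-3-oxoprop-1-en-1-yl]-1,3,4,5,7-pentamethyl-3a,4,5,7a-tetrahydro-1H-indene-4-carboxylic acid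
Conditions: 20 (2.5 equiv), PhMe, 110 °C
Reagents that add atoms: none
Why: the hydroxy lactone is in ring–chain equilibrium with the C5 aldehyde carboxylate (favoured once the basic ylide has taken the acid proton), and Wittig olefination with the stabilised formyl ylide should give the E trisubstituted enal under the thermodynamic control typical of stabilised ylides.

**Step 11**
Reactants: 21 enal acid; 22 diethyl benzylphosphonate
Product: 23 27-nor-zyggomphic acid B
Conditions: 22 (1.5 equiv), NaH (3.2 equiv), THF, 0 → 23 °C; then 1 M HCl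
Reagents that add atoms: none
Why: Horner–Wadsworth–Emmons olefination of the enal with the benzylphosphonate carbanion (the carboxylate is a spectator) should give the E styryl bond and hence the E,E diene, and acidification returns the free acid.

**Compound list**

1 | (E)-4-methoxybut-3-en-2-one | CO/C=C/C(C)=O | starting material
2 | (2R,5R)-2,5-diphenylpyrrolidine | N1[C@@H](c2ccccc2)CC[C@@H]1c1ccccc1 | starting material
3 | (E)-4-[(2R,5R)-2,5-diphenylpyrrolidin-1-yl]but-3-en-2-one | CC(=O)/C=C/N1[C@@H](c2ccccc2)CC[C@@H]1c1ccccc1 | intermediate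
4 | potassium dienolate of 3 | [K+].C=C([O-])/C=C/N1[C@@H](c2ccccc2)CC[C@@H]1c1ccccc1 | intermediate
5 | (E)-3-(tert-butyldimethylsilyloxy)-1-[(2R,5R)-2,5-diphenylpyrrolidin-1-yl]buta-1,3-diene | C=C(O[Si](C)(C)C(C)(C)C)/C=C/N1[C@@H](c2ccccc2)CC[C@@H]1c1ccccc1 | intermediate
6 | 2,3-dimethylmaleic anhydride | CC1=C(C)C(=O)OC1=O | starting material
7 | endo cycloadduct, 5-(tert-butyldimethylsilyloxy)-7-[(2R,5R)-2,5-diphenylpyrrolidin-1-yl]-3a,7a-dimethyl-3a,4,7,7a-tetrahydro-2-benzofuran-1,3-dione (amine cis to the anhydride) | CC(C)(C)[Si](C)(C)OC1=C[C@@H](N2[C@@H](c3ccccc3)CC[C@@H]2c2ccccc2)[C@@]2(C)C(=O)OC(=O)[C@@]2(C)C1 | intermediate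
8 | beta-amino ketone, 7-[(2R,5R)-2,5-diphenylpyrrolidin-1-yl]-3a,7a-dimethylhexahydro-2-benzofuran-1,3,5-trione | O=C1C[C@@H](N2[C@@H](c3ccccc3)CC[C@@H]2c2ccccc2)[C@@]2(C)C(=O)OC(=O)[C@@]2(C)C1 | intermediate
9 | (3aS,7aR)-3a,7a-dimethyl-3a,7a-dihydro-2-benzofuran-1,3,5(4H)-trione | O=C1C=C[C@@]2(C)C(=O)OC(=O)[C@@]2(C)C1 | intermediate
10 | isopropenylmagnesium bromide | C=C(C)[Mg]Br | starting material
11 | trimethylsilyl enol ether of the C3a-isopropenyl ketone (isopropenyl cis to the ring-fusion methyls) | C[Si](C)(C)OC1=C[C@H](C(C)=C)[C@@]2(C)C(=O)OC(=O)[C@@]2(C)C1 | intermediate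
12 | (E)-but-2-en-1-yl methyl carbonate | C/C=C/COC(=O)OC | starting material
13 | C7 ketone bearing C3a isopropenyl and C7a (2R)-but-3-en-2-yl (mutually trans), anhydride intact | O=C1[C@@H]([C@H](C)C=C)[C@H](C(C)=C)[C@@]2(C)C(=O)OC(=O)[C@@]2(C)C1 | intermediate
14 | 1,3,4,5-tetramethyl-7-oxo-3a,4,5,6,7,7a-hexahydro-1H-indene-4,5-dicarboxylic anhydride (trans-fused) | O=C1C[C@]2(C)C(=O)OC(=O)[C@]2(C)[C@H]2C(C)=C[C@@H](C)[C@H]12 | intermediate
15 | lithium C6=C7 enolate of 14 | [Li+].[O-]C1=C[C@]2(C)C(=O)OC(=O)[C@]2(C)[C@H]2C(C)=C[C@@H](C)[C@H]12 | intermediate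
16 | C7 enol triflate of 14 | O=S(=O)(OC1=C[C@]2(C)C(=O)OC(=O)[C@]2(C)[C@H]2C(C)=C[C@@H](C)[C@H]12)C(F)(F)F | intermediate
17 | 1,3,4,5,7-pentamethyl-3a,4,5,7a-tetrahydro-1H-indene-4,5-dicarboxylic anhydride | CC1=C[C@]2(C)C(=O)OC(=O)[C@]2(C)[C@H]2C(C)=C[C@@H](C)[C@H]12 | intermediate
18 | diisobutylaluminium hemiacetal at the C5-bound carbon | CC1=C[C@]2(C)C(O[Al](CC(C)C)CC(C)C)OC(=O)[C@]2(C)[C@H]2C(C)=C[C@@H](C)[C@H]12 | intermediate
19 | hydroxy lactone (hemiacetal carbon on C5, lactone carbonyl on C4; both hemiacetal epimers) | CC1=C[C@]2(C)C(O)OC(=O)[C@]2(C)[C@H]2C(C)=C[C@@H](C)[C@H]12 | intermediate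
20 | 2-(triphenylphosphoranylidene)propanal | CC(C=O)=P(c1ccccc1)(c1ccccc1)c1ccccc1 | starting material
21 | 5-[(1E)-2-methyl-3-oxoprop-1-en-1-yl]-1,3,4,5,7-pentamethyl-3a,4,5,7a-tetrahydro-1H-indene-4-carboxylic acid | CC1=C[C@](C)(/C=C(C)/C=O)[C@](C)(C(=O)O)[C@H]2C(C)=C[C@@H](C)[C@H]12 | intermediate
22 | diethyl benzylphosphonate | CCOP(=O)(Cc1ccccc1)OCC | starting material
23 | 27-nor-zyggomphic acid B, 1,3,4,5,7-pentamethyl-5-[(1E,3E)-2-methyl-4-phenylbuta-1,3-dien-1-yl]-3a,4,5,7a-tetrahydro-1H-indene-4-carboxylic acid | CC1=C[C@](C)(/C=C(C)/C=C/c2ccccc2)[C@](C)(C(=O)O)[C@H]2C(C)=C[C@@H](C)[C@H]12 | target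

**Total step count:** 11. **Longest linear sequence:** 11 steps (1 → 23).

**Steps most likely to fail**

Step 3. The fully substituted anhydride may add too slowly, so that C-acylation of the enamine by the anhydride or decay of the diene competes. In addition, because the amine-bearing centre is erased, any mixing of endo/exo or facial pathways lowers the enantiomeric purity of 9. The fallback sets out from 6 and returns at 9, replacing auxiliary control by desymmetrisation of a meso intermediate. Heating 6 with buta-1,3-diene (sealed vessel, 180 °C) gives meso cis-1,2-dimethylcyclohex-4-ene-1,2-dicarboxylic anhydride F1. Cinchona-alkaloid-mediated methanolysis (quinidine or quinine, MeOH, PhMe, −55 °C, the pseudo-enantiomer chosen so that the free acid sits on the future C5) gives the hemiester 2-(methoxycarbonyl)-1,2-dimethylcyclohex-4-ene-1-carboxylic acid F2. Iodolactonisation (I2, KI, NaHCO3) ties that acid to the ring alkene and so fixes which ring carbon is oxygenated, giving methyl 4-iodo-1,2-dimethyl-7-oxo-6-oxabicyclo[3.2.1]octane-2-carboxylate F3. DBU removes HI to give the bridged allylic lactone methyl 1,2-dimethyl-7-oxo-6-oxabicyclo[3.2.1]oct-3-ene-2-carboxylate F4. KOH in aqueous methanol cleaves lactone and ester to 5-hydroxy-1,2-dimethylcyclohex-3-ene-1,2-dicarboxylic acid F5. MnO2 oxidises the allylic alcohol to 1,2-dimethyl-5-oxocyclohex-3-ene-1,2-dicarboxylic acid F6, which closes with Ac2O to 9.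

Step 5. The congested enolate may attack the unsubstituted allyl terminus, giving the linear crotyl ketone, or catalyst control over C1 may be weak against the substrate's own bias. The fallback sets out from 11 and returns at 13, setting C1 by substrate control. A Mukaiyama aldol reaction of 11 with acetaldehyde (TiCl4, CH2Cl2, −78 °C) gives the C7a 1-hydroxyethyl ketone F7. Mesylation (MsCl, Et3N) gives the mesylate F8, and DBU gives the (E)-ethylidene enone F9, in which allylic strain holds the C3a isopropenyl group pseudo-axial. Lithium divinylcuprate, (CH2=CH)2CuLi, in THF at −78 °C should add to the exocyclic β-carbon from the face opposite that group, which sets the same C1 configuration as in 13. Protonation may first give the C7a epimer of 13 F10, which catalytic DBU in PhMe should equilibrate to the trans-diequatorial ketone 13.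

Step 9. Hydride may also be delivered to the C4-bound carbonyl, or a second hydride transfer may take the C5 carbon on to the alcohol (lactone) level. The fallback sets out from 17 and returns at 19. Ring opening with lithium ethanethiolate (EtSLi, THF, −78 → 0 °C) is a reversible acyl transfer that should settle on the less congested C5 carbonyl and gives the S-ethyl thioester acid F11. Fukuyama reduction (Et3SiH, Pd/C, acetone) converts the thioester into the aldehyde without over-reduction, and the aldehyde acid closes to 19.

**Further compounds**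

F1 | step 3 | cis-1,2-dimethylcyclohex-4-ene-1,2-dicarboxylic anhydride (meso) | C[C@@]12CC=CC[C@]1(C)C(=O)OC2=O
F2 | step 3 | 2-(methoxycarbonyl)-1,2-dimethylcyclohex-4-ene-1-carboxylic acid (acid on the future C5) | COC(=O)[C@]1(C)CC=CC[C@]1(C)C(=O)O
F3 | step 3 | methyl 4-iodo-1,2-dimethyl-7-oxo-6-oxabicyclo[3.2.1]octane-2-carboxylate | COC(=O)[C@]1(C)C[C@@H](I)[C@H]2C[C@]1(C)C(=O)O2
F4 | step 3 | methyl 1,2-dimethyl-7-oxo-6-oxabicyclo[3.2.1]oct-3-ene-2-carboxylate | COC(=O)[C@]1(C)C=C[C@H]2C[C@]1(C)C(=O)O2
F5 | step 3 | 5-hydroxy-1,2-dimethylcyclohex-3-ene-1,2-dicarboxylic acid | OC(=O)[C@]1(C)C=C[C@H](O)C[C@]1(C)C(=O)O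
F6 | step 3 | 1,2-dimethyl-5-oxocyclohex-3-ene-1,2-dicarboxylic acid | O=C1C=C[C@@](C)(C(=O)O)[C@@](C)(C(=O)O)C1
F7 | step 5 | C7a 1-hydroxyethyl ketone (aldol; carbinol epimers) | O=C1[C@@H](C(C)O)[C@H](C(C)=C)[C@@]2(C)C(=O)OC(=O)[C@@]2(C)C1
F8 | step 5 | mesylate of F7 | O=C1[C@@H](C(C)OS(C)(=O)=O)[C@H](C(C)=C)[C@@]2(C)C(=O)OC(=O)[C@@]2(C)C1
F9 | step 5 | (E)-ethylidene enone | O=C1/C(=C/C)[C@H](C(C)=C)[C@@]2(C)C(=O)OC(=O)[C@@]2(C)C1
F10 | step 5 | C7a epimer of 13 | O=C1[C@H]([C@H](C)C=C)[C@H](C(C)=C)[C@@]2(C)C(=O)OC(=O)[C@@]2(C)C1
F11 | step 9 | S-ethyl thioester acid (thioester on C5, acid on C4) | CC1=C[C@](C)(C(=O)SCC)[C@](C)(C(=O)O)[C@H]2C(C)=C[C@@H](C)[C@H]12
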